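The data were generated by integration for an exercise; noise was put on by code.

E is a way station, so follow one molecule of G: it enters E when it leaves G and waits there before passing on to Z, and where E stands flat the flow in equals the flow out, which makes the height of the peak the flow times the wait.

| setting | cedar | alder | larch | flask |
|---|---|---|---|---|
| G | 20 mM | 20 mM | 10 mM | 20 mM |
| Q | 0.51 mM | 1.1 mM | 0.76 mM | 0.76 mM |
| remark | run made earlier | run made earlier | run made earlier |  |
| time |  |  |  | 6.0 d |

| run | time / d | E / % | G / % |
|---|---|---|---|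
| cedar | 0.833 | 4.4 | 94.3 |
| cedar | 1.25 | 7.5 | 86.9 |
| cedar | 2.08 | 13.6 | 71.1 |
| cedar | 3.00 | 17.2 | 53.0 |
| cedar | 5.00 | 15.6 | 22.7 |
| alder | 0.833 | 9.2 | 86.5 |
| alder | 1.25 | 15.7 | 75.1 |
| alder | 2.08 | 23.8 | 50.2 |
| alder | 3.00 | 23.3 | 28.1 |
| alder | 5.00 | 13.7 | 6.6 |
| larch | 0.833 | 3.9 | 94.3 |
| larch | 1.25 | 7.2 | 90.3 |
| larch | 2.08 | 11.6 | 75.5 |
| larch | 3.00 | 16.1 | 58.8 |
| larch | 5.00 | 15.5 | 28.2 |

(readings scatter by 0.5 percentage points)

- on the list of suspects stand: G + Q -> L + E; G + L -> E + L; E <-> Z

- time, not beyond 6.0 d, at which the flask holds most E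
- the amount of E, in percent of the G charged, at that time
- earliest time at which at least nineteen twentieths of that best amount are there, in d
- latest time at which they still are, in d

Read the wait from alder, where E reads 23.8% and 23.3% at 2.08 d and 3.00 d while G falls by a fraction 0.240 /d of its charge: dividing the mean E by this flow gives the net stay of a molecule in E, return from Z counted, 0.980 d (a mean residence time). Take the peak of the flask to lie in that same window, give it the flow interpolated straight in Q between alder and cedar's 0.197 /d, which is 0.215 /d, and multiply by the stay to commit to a height of 21.1%.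

The forecast, “Setting supply against loss”, gave 21% at 3 d, with the asked share of that best held from 2.4 d to 3.75 d.

The flask gives 20.9% at 2.90 d, with the asked share of that best held from 2.32 d to 3.59 d.

    G + Q → L + E (k = 0.339 /M/h)
    G + L → E + L, rate k2*[L]*[G] (k = 90.2 /M/h)
    E ⇌ Z (K = 14.6, k = 0.0472 /h)

Carry the stay unchanged to the neighbour flask charged with 50 mM of G. Its best of 27.3% then means a flow at its peak of 0.279 /d, larger than the 0.213 /d of the flask. At 6.00 d that neighbour flask holds 1.26% of its G and 89.9% as Z.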